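**Assumptions.** The target has no stereocenters (it is achiral), so "single enantiomer" is moot. 3-(Benzyloxy)-4-methoxybenzaldehyde and 2',4'-dihydroxyacetophenone are taken as commercial. I assume TIPSCl silylates the 4-OH of 2',4'-dihydroxyacetophenone selectively, because the 2-OH is chelated to the carbonyl.

## Retrosynthetic overview
1. The target comes from late-stage C3'-prenylation (proposed new Pd/isoprene hydroarylation) of the 2',4'-dihydroxy-7-O-TIPS isoflavone **11**. C3' is the only ring position flanked by two OH groups.
2. The isoflavone skeleton (C3–C1' bond) is made by Suzuki–Miyaura coupling of 3-iodochromone **9** with aryl-Bpin **5**. The B-ring benzyl groups are then removed by hydrogenolysis before the prenyl alkene exists.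
3. The pyranone ring is formed from 2-hydroxyacetophenone **7** by enaminone formation and I2-mediated cyclization.
4. The B-ring 1,2,4-trioxygenation pattern comes from a Baeyer–Villiger/Dakin-type aryl-formate route on the isovanillin derivative **1**.
5. Order of ring construction: the A ring (commercial) and B ring (commercial) are already present, then the pyranone, then the biaryl-type C3–C1' bond, then the prenyl group.

## Route

**Step 1**
Reactants: **1** 3-(benzyloxy)-4-methoxybenzaldehyde
Product: **2** 3-(benzyloxy)-4-methoxyphenol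
Conditions: (i) mCPBA, CH2Cl2, 0 °C → rt; (ii) K2CO3, MeOH, rt
Reagents that add atoms: mCPBA, O=C(OO)c1cccc(Cl)c1 (supplies the phenol O)
Why: Baeyer–Villiger (Dakin-type) oxidation of an electron-rich aryl aldehyde migrates the aryl group to give the aryl formate, and methanolysis releases the phenol. This sets the 1,2,4-trioxygenation pattern, and benzyl and methyl ethers are untouched.

**Step 2**
Reactants: **2**
Product: **3** 1,3-bis(benzyloxy)-4-methoxybenzene
Conditions: BnBr, K2CO3, DMF, rt
Reagents that add atoms: benzyl bromide, BrCc1ccccc1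
Why: Williamson O-benzylation of the free phenol.

**Step 3**
Reactants: **3**
Product: **4** 1-iodo-2,4-bis(benzyloxy)-5-methoxybenzene
Conditions: NIS, MeCN, rt
Reagents that add atoms: N-iodosuccinimide, O=C1CCC(=O)N1I
Why: Electrophilic iodination goes to the position ortho to one OBn and para to the other. That position is the most activated and least hindered, since C2 lies between the two OBn groups and C5 is activated only by OMe.

**Step 4**
Reactants: **4**
Product: **5** 2-[2,4-bis(benzyloxy)-5-methoxyphenyl]-4,4,5,5-tetramethyl-1,3,2-dioxaborolane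
Conditions: B2pin2, PdCl2(dppf) (3 mol%), KOAc, 1,4-dioxane, 90 °C
Reagents that add atoms: bis(pinacolato)diboron, CC1(C)OB(OC1(C)C)B1OC(C)(C)C(C)(C)O1
Why: Miyaura borylation, with benzyl ethers, OMe and arene all inert.

**Step 5**
Reactants: **6** 2',4'-dihydroxyacetophenone
Product: **7** 1-[2-hydroxy-4-(triisopropylsilyloxy)phenyl]ethan-1-one
Conditions: TIPSCl, imidazole, DMF, rt
Reagents that add atoms: triisopropylsilyl chloride, CC(C)[Si](Cl)(C(C)C)C(C)C
Why: Silylation occurs at the more acidic and accessible 4-OH, while the 2-OH is H-bonded to the ketone. TIPS survives the later Suzuki base and is removed under neutral fluoride conditions.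

**Step 6**
Reactants: **7**
Product: **8** (E)-3-(dimethylamino)-1-[2-hydroxy-4-(triisopropylsilyloxy)phenyl]prop-2-en-1-one
Conditions: DMF-DMA, toluene, 110 °C
Reagents that add atoms: N,N-dimethylformamide dimethyl acetal, CN(C)C(OC)OC
Why: The acetyl methyl condenses with the amide acetal to give the enaminone, the standard precursor for chromone C2.

**Step 7**
Reactants: **8**
Product: **9** 3-iodo-7-(triisopropylsilyloxy)-4H-chromen-4-one
Conditions: I2, CH2Cl2, rt, then aq Na2S2O3
Reagents that add atoms: iodine, II
Why: The enaminone is iodinated at its α-carbon, then the phenol OH closes onto the iminium and Me2NH is lost, closing the pyranone ring. This is the known enaminone-to-3-iodochromone cyclization.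

**Step 8**
Reactants: **9** and **5**
Product: **10** 2',4'-bis(benzyloxy)-5'-methoxy-7-(triisopropylsilyloxy)isoflavone
Conditions: Pd(PPh3)4 (5 mol%), 2 M aq Na2CO3, DME, 80 °C (5: 1.5 equiv)
Reagents that add atoms: none
Why: Suzuki–Miyaura coupling of the 3-iodochromone with the arylboronate forms the C3–C1' bond and completes the isoflavone skeleton.

**Step 9**
Reactants: **10**
Product: **11** 2',4'-dihydroxy-5'-methoxy-7-(triisopropylsilyloxy)isoflavone
Conditions: H2 (1 atm), 10% Pd/C, EtOAc/MeOH, rt, short reaction time
Reagents that add atoms: none (H2 adds only hydrogen)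
Why: Hydrogenolysis of both aryl benzyl ethers is done before the prenyl alkene is present, so the alkene cannot be reduced. The chromone C2=C3 bond, OMe and OTIPS survive.

**Step 10 (key step)**
Reactants: **11**
Product: **12** 3-[2,4-dihydroxy-5-methoxy-3-(3-methylbut-2-en-1-yl)phenyl]-7-(triisopropylsilyloxy)-4H-chromen-4-one
Conditions: isoprene (10 equiv), Pd2(dba)3 (2.5 mol%), DPEphos (6 mol%), (PhO)2P(O)OH (10 mol%), PhMe, 60 °C, sealed tube
Reagents that add atoms: isoprene, C=CC(C)=C (adds C5H8 as the prenyl group)
Why: Proposed new method: Pd(0) and a Brønsted acid generate L2Pd–H, which adds to isoprene at the isopropenyl CH2 terminus to give an η3-prenyl-Pd phenoxide ion pair. O-Prenylation is reversible under Pd(0)/acid (Tsuji–Trost ionization of aryl prenyl ethers), while attack of the most nucleophilic carbon, C3' between the two OH groups, at the less-substituted π-allyl terminus is irreversible. This gives C3'-linear prenyl exclusively, not reverse-prenyl, O-prenyl, or A-ring C8 (TIPS-protected, electron-poor) products; the closest known reactions are Pd–H hydrofunctionalization of isoprene and Tsuji–Trost C-allylation of naphthols/phenols.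

**Step 11**
Reactants: **12**
Product: **13** Piscisoflavone A
Conditions: TBAF, AcOH (1:1), THF, 0 °C → rt
Reagents that add atoms: none (F– leaves as TIPSF; H from AcOH)
Why: Buffered fluoride desilylation removes the TIPS group and leaves the free phenols, prenyl alkene and isoflavone intact.

## Compound list
1 | 3-(benzyloxy)-4-methoxybenzaldehyde | COc1ccc(C=O)cc1OCc1ccccc1 | starting material
2 | 3-(benzyloxy)-4-methoxyphenol | COc1ccc(O)cc1OCc1ccccc1 | intermediate
3 | 1,3-bis(benzyloxy)-4-methoxybenzene | COc1ccc(OCc2ccccc2)cc1OCc1ccccc1 | intermediate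
4 | 1-iodo-2,4-bis(benzyloxy)-5-methoxybenzene | COc1cc(I)c(OCc2ccccc2)cc1OCc1ccccc1 | intermediate
5 | 2-[2,4-bis(benzyloxy)-5-methoxyphenyl]-4,4,5,5-tetramethyl-1,3,2-dioxaborolane | COc1cc(B2OC(C)(C)C(C)(C)O2)c(OCc2ccccc2)cc1OCc1ccccc1 | intermediate
6 | 2',4'-dihydroxyacetophenone | CC(=O)c1ccc(O)cc1O | starting material
7 | 1-[2-hydroxy-4-(TIPSO)phenyl]ethanone | CC(=O)c1ccc(O[Si](C(C)C)(C(C)C)C(C)C)cc1O | intermediate
8 | (E)-3-(dimethylamino)-1-[2-hydroxy-4-(TIPSO)phenyl]prop-2-en-1-one | CN(C)/C=C/C(=O)c1ccc(O[Si](C(C)C)(C(C)C)C(C)C)cc1O | intermediate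
9 | 3-iodo-7-(TIPSO)chromone | O=c1c(I)coc2cc(O[Si](C(C)C)(C(C)C)C(C)C)ccc12 | intermediate
10 | 2',4'-bis(benzyloxy)-5'-methoxy-7-(TIPSO)isoflavone | COc1cc(-c2coc3cc(O[Si](C(C)C)(C(C)C)C(C)C)ccc3c2=O)c(OCc2ccccc2)cc1OCc1ccccc1 | intermediate
11 | 2',4'-dihydroxy-5'-methoxy-7-(TIPSO)isoflavone | COc1cc(-c2coc3cc(O[Si](C(C)C)(C(C)C)C(C)C)ccc3c2=O)c(O)cc1O | intermediate
12 | 3'-prenyl-2',4'-dihydroxy-5'-methoxy-7-(TIPSO)isoflavone | COc1cc(-c2coc3cc(O[Si](C(C)C)(C(C)C)C(C)C)ccc3c2=O)c(O)c(CC=C(C)C)c1O | intermediate
13 | Piscisoflavone A | COc1cc(-c2coc3cc(O)ccc3c2=O)c(O)c(CC=C(C)C)c1O | target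

## Totals
Total steps: 11. Longest linear sequence: 8 steps (1 → 2 → 3 → 4 → Suzuki → hydrogenolysis → prenylation → desilylation). The A-ring branch is 3 steps before the Suzuki.

## Three steps most likely to fail
1. **Step 10 (proposed new Pd/isoprene C3'-hydroarylation).** It may give O-prenyl ether, reverse-prenyl product, or chromane cyclization.
   Fallback (known chemistry): move prenylation to the B ring. Use the bis-MOM ether of 4-methoxyresorcinol, lithiate C2 between the two OMOM groups (n-BuLi/TMEDA), then add prenyl bromide with CuI. Follow with NIS iodination, Miyaura borylation, Suzuki with **9**, MOM removal (ZnBr2/n-PrSH) and TBAF.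
2. **Step 8 (Suzuki).** The electron-rich 2,4-dialkoxyaryl-Bpin is prone to protodeboronation under aqueous base.
   Fallback: Negishi coupling. Convert iodide **4** to the arylzinc (t-BuLi, ZnCl2) and couple it with iodochromone **9** under Pd(PPh3)4.
3. **Step 9 (hydrogenolysis).** It risks over-reduction of chromone C2=C3 or incomplete debenzylation.
   Fallback: change the B-ring protecting group to MOM (from 4-methoxyresorcinol bis-MOM ether), and remove it with HCl/MeOH before the prenylation step.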